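## Analysis of the target

The target is a flavone: a benzo-γ-pyrone (rings A and C) with a 2,4-dihydroxyphenyl group (ring B) on C2. It has no stereocentre, so the whole problem is the oxygenation pattern and telling seven oxygen substituents apart. Ring A is a hexasubstituted benzene: C5 carries the only free hydroxyl, C6, C7 and C8 carry methyl ethers, and C4a and C8a are the fusion atoms. C3 of ring C carries a fourth methyl ether, and ring B has free hydroxyls at C2' and C4'. The sensitive points are three. Ring A is electron-rich, and its 5-hydroxy-8-methoxy pair invites oxidation to a 5,8-quinone. Ring B is a resorcinol that is easily oxidised. The pyrone opens in strong base and could then re-close onto the C2' hydroxyl. The difficulty is to leave exactly one free hydroxyl among four contiguous oxygenated carbons of ring A while C3 stays a methyl ether. The plan rests on one feature: the free hydroxyl sits at C5, peri to the C4 carbonyl, and in the 5-deoxy compound C5–H is the only hydrogen left on ring A, so a carbonyl-directed C–H oxygenation can reach that position and no other.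

## Retrosynthetic reasoning

The last operation is the release of the two ring B phenols, so 17 is traced back to the bis-pivalate 16 by cutting the two acyl C–O bonds. Esters are chosen because the oxidation that comes before needs ring B electron-poor and acid-stable. Their removal by mild methanolysis leaves the four methyl ethers, the chelated C5 hydroxyl and the pyrone alone.

In 16 the C5–O bond is cut, which leads to the 5-deoxyflavone 14. This is the central disconnection. It turns the hexasubstituted ring A into a pentasubstituted 6,7,8-trimethoxy ring, and the free hydroxyl is distinguished from the three methyl ethers by the way it is made, not by selective methylation or demethylation. The forward reaction has to metalate C5–H from the C4 carbonyl and oxygenate it without oxidising ring A further. It therefore runs through the trifluoroacetate 15, which masks the new phenol until work-up.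

Ring C of 14 is opened at O1–C2, giving the 1,3-diketone 13, and 13 is cut at C2–C3, giving the aryl ester 12. The C3 methoxy group then arrives as the α-methoxy group of a ketone, and no oxidation at C3 is ever needed. The forward steps are an intramolecular acyl transfer from oxygen to the enolate carbon and an acid cyclodehydration. Only the ring A phenol is free in 13, so the pyrone can close on one side only.

The ester C–O bond of 12 is cut to the hydroxy ketone 7 and the acid chloride 11. This is the convergent point that joins the ring A half and the ring B half.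

In 7 the aryl–acyl bond (the future C4a–C4) is cut, which leads back through the boron chelate 6 to the aryl methoxyacetate 5, and 5 comes from the phenol 3 and the acid chloride 4. The acyl group has to migrate from oxygen to an ortho carbon. In 5 only one ortho position is free and the para position is blocked, so the regiochemistry is fixed by the substrate.

The phenol oxygen of 3, the future O1, replaces the formyl group of the aldehyde 1. The forward reaction is a peroxide oxidation with aryl migration through the formate 2.

The acid chloride 11 comes from the acid 10, and 10 from the dihydroxy acid 8 by acylation of both phenols. The carboxyl group is acylated as well, to the mixed anhydride 9, and is freed again by water.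

## Alternatives that were turned down

Alternative 1: Ring C is cut at C4a–C4, C4–C3 and O1–C2. The pieces are the iodoresorcinol A2, the arylacetylene A3 and a one-carbon carbonyl unit, joined in a palladium-catalysed carbonylative coupling under PdCl2(PPh3)2 in an amine. The phenol oxygen then adds to the alkyne in the 6-endo mode and gives the flavone A1. In its favour, the assembly is convergent, and A2 has a mirror plane through the C–I bond, so either hydroxyl gives the same product. The C5 hydroxyl is present from the start, so on that point this route is stronger than the chosen one, which has to create it late. Against it, A1 has no oxygen at C3. That oxygen would have to be added by oxidation of an electron-rich 5-hydroxyflavone, then methylated selectively beside the C5 hydroxyl, before the benzyl ethers are removed. This means at least three further steps, one of them an oxidation no safer than the one avoided. Oxidative addition into a very electron-rich aryl iodide flanked by two free hydroxyls is slow, closure in the 5-exo mode competes with the 6-endo mode, and A2 is itself a hexasubstituted benzene that needs its own synthesis. The chosen route offers the C3 methoxy group from the first carbon–carbon bond onward and a ring A precursor bought as a simple aldehyde.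

Alternative 2: Ring C is cut at O1–C8a and C4–C4a. Fluoride releases the aryne A7 from the silyl triflate A5. The enolate oxygen of the α-methoxy β-keto ester A6 adds to it, and the aryl anion closes onto the ester to give the pentamethoxyflavone A4. In its favour, A7 is symmetric, so no regiochemistry arises, and the 2-aryl and 3-methoxy groups are both set in one ring-forming step. The endgame is a chelation-controlled cleavage of the C5 methyl ether peri to the carbonyl by a boron or aluminium halide, which would also strip the benzyl ethers. That reaction type is well established and is at least as dependable as a C–H oxidation. Against it, β-keto ester enolates normally attack arynes through carbon and end in insertion into the C–C bond, so the O-arylation pathway needed here is the uncertain one, and A7 is shielded by methoxy groups on both sides. A5 is a hexasubstituted benzene with adjacent silyl and triflate groups and takes a long sequence to make. The C3 ether also sits next to the carbonyl and must survive the demethylation. The chosen route offers standard reactions up to its single risky step and needs no bespoke aryne precursor.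

Alternative 3: Ring A is built last by cutting C4a–C5. Heating the cyclobutenone A9 opens it to the vinylketene A10. The methoxy group on the quaternary carbon rotates outward, which puts the pyranonyl group cis to the ketene. A 6π closure onto C5 of the pyranone followed by tautomerisation gives the phenol A8, and only hydrogenolysis remains. In its favour, the ketene carbon becomes C5 with its free hydroxyl and the three methoxy groups are placed by construction. No electron-rich arene is ever oxidised. On the differentiation problem this is the cleanest answer of all and stronger than the chosen route. Against it, A9 requires the pyranone A12 to be metalated at C6 and added to the squarate A11. γ-Pyrones tend to undergo addition and ring opening with organolithiums, and the metalation must compete with the benzylic and ring B positions. The hindered tertiary alkoxide must then be methylated, and A12 needs several steps of its own. The route is longer and has two or three uncertain steps where the chosen one has one. The chosen route offers cheap starting materials and a short, conventional path to the substrate of its key step.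

Key step: step 8

Remark on the chemistry: methoxyacetyl chloride (4), the acid chloride of methoxyacetic acid, is taken as a catalogue chemical. Diketone 13 is written in its keto form and is racemic at C2, a centre that disappears on cyclisation.

## Route

Step 1
Reactants: 1 2,3,4-trimethoxybenzaldehyde
Product: 3 2,3,4-trimethoxyphenol, via 2,3,4-trimethoxyphenyl formate 2 (not isolated)
Conditions: H2O2 (30% aq.), H2SO4 (cat.), MeOH, rt
Reagents that add atoms: hydrogen peroxide, OO
Why: Acid-catalysed Dakin oxidation: the peroxide adds to the aldehyde and the aryl group, made migration-prone by the ortho and para methoxy groups, shifts to oxygen to give formate 2. Acidic methanol cleaves 2 in the same flask to the phenol.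

Step 2
Reactants: 3 2,3,4-trimethoxyphenol; 4 methoxyacetyl chloride
Product: 5 2,3,4-trimethoxyphenyl methoxyacetate
Conditions: Et3N, DMAP (cat.), CH2Cl2, 0 °C to rt
Reagents that add atoms: none
Why: Plain DMAP-catalysed O-acylation of a phenol by an acid chloride; nothing else in 3 is nucleophilic.

Step 3
Reactants: 5 2,3,4-trimethoxyphenyl methoxyacetate
Product: 7 1-(2-hydroxy-3,4,5-trimethoxyphenyl)-2-methoxyethan-1-one, via difluoroboron chelate 6 (not isolated)
Conditions: BF3·OEt2 (neat, excess), 70 °C; then MeOH/H2O, 60 °C
Reagents that add atoms: none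
Why: Fries rearrangement: BF3 activates the aryl ester and the acyl group moves to C6, the only free position ortho to the oxygen (the para position carries a methoxy group). The product is held as the six-membered chelate 6, which pulls the equilibrium to the ortho-hydroxy ketone and is hydrolysed on warming with aqueous methanol. BF3 is too mild to cleave the aryl methyl ethers.

Step 4
Reactants: 8 2,4-dihydroxybenzoic acid
Product: 10 2,4-bis(2,2-dimethylpropanoyloxy)benzoic acid, via pivalic mixed anhydride 9 (not isolated)
Conditions: PivCl (3.3 equiv), pyridine, DMAP (cat.), CH2Cl2, 0 °C to rt; then H2O, THF, rt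
Reagents that add atoms: pivaloyl chloride, CC(C)(C)C(Cl)=O; water, O
Why: Acylation with excess acid chloride: the carboxylate forms the mixed anhydride first, which can also pass a pivaloyl group to the neighbouring C2 hydroxyl through a six-membered transition state, and DMAP completes both phenol esters. Water then cleaves only the anhydride 9, which is far more labile than the hindered aryl pivalates.

Step 5
Reactants: 10 2,4-bis(2,2-dimethylpropanoyloxy)benzoic acid
Product: 11 2,4-bis(2,2-dimethylpropanoyloxy)benzoyl chloride
Conditions: (COCl)2, DMF (cat.), CH2Cl2, 0 °C to rt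
Reagents that add atoms: oxalyl chloride, O=C(Cl)C(Cl)=O
Why: Acid chloride formation through the chloroiminium salt from DMF; the conditions are neutral and leave the aryl pivalates alone, as in the ortho-acyloxybenzoyl chlorides that are stable reagents.

Step 6
Reactants: 7 1-(2-hydroxy-3,4,5-trimethoxyphenyl)-2-methoxyethan-1-one; 11 2,4-bis(2,2-dimethylpropanoyloxy)benzoyl chloride
Product: 12 4-{[6-(methoxyacetyl)-2,3,4-trimethoxyphenoxy]carbonyl}-1,3-phenylene bis(2,2-dimethylpropanoate)
Conditions: Et3N, DMAP (0.2 equiv), CH2Cl2, 0 °C to rt
Reagents that add atoms: none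
Why: O-Aroylation of the phenol, the first stage of a Baker–Venkataraman flavone synthesis. The phenol is hydrogen-bonded to the ketone and flanked by a methoxy group, so the acylpyridinium from DMAP is used; the amine base is too weak to enolise the ketone.

Step 7
Reactants: 12 4-{[6-(methoxyacetyl)-2,3,4-trimethoxyphenoxy]carbonyl}-1,3-phenylene bis(2,2-dimethylpropanoate)
Product: 14 4-(3,6,7,8-tetramethoxy-4-oxo-4H-chromen-2-yl)-1,3-phenylene bis(2,2-dimethylpropanoate), via 1,3-diketone 13 (not isolated)
Conditions: LiN(SiMe3)2 (2.5 equiv), THF, −78 to −10 °C; aq. NH4Cl; crude, then TsOH·H2O (0.2 equiv), toluene, 90 °C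
Reagents that add atoms: none
Why: Baker–Venkataraman rearrangement: the lithium enolate of the α-methoxy ketone attacks the neighbouring aryl ester through a six-membered transition state (an intramolecular Claisen condensation) and forms C2–C3; the hindered pivalates are spared by the low temperature and the non-nucleophilic base. Acid then closes O1–C2 by 6-exo-trig addition of the ring A phenol to the aroyl ketone and dehydration. Only the ring A phenol is free, so the pyrone forms on that side alone.

Step 8
Reactants: 14 4-(3,6,7,8-tetramethoxy-4-oxo-4H-chromen-2-yl)-1,3-phenylene bis(2,2-dimethylpropanoate)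
Product: 16 4-(5-hydroxy-3,6,7,8-tetramethoxy-4-oxo-4H-chromen-2-yl)-1,3-phenylene bis(2,2-dimethylpropanoate), via C5 trifluoroacetate 15 (not isolated)
Conditions: [RuCl2(p-cymene)]2 (5 mol %), PhI(OCOCF3)2 (1.1 equiv, in portions), TFA/TFAA, 80 °C; then aq. NaHCO3, rt
Reagents that add atoms: [bis(trifluoroacetoxy)iodo]benzene, O=C(OI(OC(=O)C(F)(F)F)c1ccccc1)C(F)(F)F (its trifluoroacetate, interchangeable with that of the solvent, supplies the C5 oxygen)
Why: Chloride–trifluoroacetate exchange in TFA gives a cationic divalent ruthenium trifluoroacetate that binds the C4 carbonyl oxygen of 14. Carboxylate-assisted metalation then cleaves the peri C5–H bond and gives a five-membered ruthenacycle (Ru, O, C4, C4a, C5). PhI(OCOCF3)2 oxidises it to tetravalent ruthenium, C–O reductive elimination releases trifluoroacetate 15 and the divalent catalyst, and bicarbonate work-up hydrolyses 15 to 16. The closest known reaction type is the ketone-directed ortho C–H hydroxylation of aryl ketones, chromones and flavones with divalent ruthenium or palladium catalysts in TFA/TFAA. No ring is closed and no stereocentre is formed. Site selectivity is secured twice: C5–H is the only hydrogen on ring A, and it is the only C–H the C4 oxygen can reach through a five-membered metallacycle, since C6'–H of ring B would need a seven-membered one. Chemoselectivity comes from the two pivalates, which keep ring B electron-poor, from TFAA, which holds the new oxygen as an electron-poor trifluoroacetate until work-up, and from adding the oxidant in portions so that it is never in excess over unreacted 14.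

Step 9
Reactants: 16 4-(5-hydroxy-3,6,7,8-tetramethoxy-4-oxo-4H-chromen-2-yl)-1,3-phenylene bis(2,2-dimethylpropanoate)
Product: 17 5,2',4'-trihydroxy-3,6,7,8-tetramethoxyflavone, that is 2-(2,4-dihydroxyphenyl)-5-hydroxy-3,6,7,8-tetramethoxy-4H-chromen-4-one
Conditions: K2CO3 (3 equiv), MeOH, 0 °C to rt, under argon; then 1 M HCl
Reagents that add atoms: none
Why: Base-mediated transesterification: aryl pivalates are cleaved by methoxide at room temperature because phenoxide is a good leaving group, while the methyl ethers and the pyrone are not touched under these mild conditions. Argon protects the polyphenolate from air, and acidification returns the three phenols.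

## Compound list

1 | 2,3,4-trimethoxybenzaldehyde | COc1ccc(C=O)c(OC)c1OC | starting material
2 | 2,3,4-trimethoxyphenyl formate (not isolated) | COc1ccc(OC=O)c(OC)c1OC | intermediate
3 | 2,3,4-trimethoxyphenol | COc1ccc(O)c(OC)c1OC | intermediate
4 | methoxyacetyl chloride | COCC(Cl)=O | starting material
5 | 2,3,4-trimethoxyphenyl methoxyacetate | COCC(=O)Oc1ccc(OC)c(OC)c1OC | intermediate
6 | 2,2-difluoro-6,7,8-trimethoxy-4-(methoxymethyl)-1,3,2-benzodioxaborinine, the BF2 chelate of 7 in its zwitterionic O→B form (not isolated) | COCC1=[O+][B-](F)(F)Oc2c(OC)c(OC)c(OC)cc12 | intermediate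
7 | 1-(2-hydroxy-3,4,5-trimethoxyphenyl)-2-methoxyethan-1-one | COCC(=O)c1cc(OC)c(OC)c(OC)c1O | intermediate
8 | 2,4-dihydroxybenzoic acid | O=C(O)c1ccc(O)cc1O | starting material
9 | 2,4-bis(2,2-dimethylpropanoyloxy)benzoic 2,2-dimethylpropanoic anhydride (not isolated) | CC(C)(C)C(=O)OC(=O)c1ccc(OC(=O)C(C)(C)C)cc1OC(=O)C(C)(C)C | intermediate
10 | 2,4-bis(2,2-dimethylpropanoyloxy)benzoic acid | CC(C)(C)C(=O)Oc1ccc(C(=O)O)c(OC(=O)C(C)(C)C)c1 | intermediate
11 | 2,4-bis(2,2-dimethylpropanoyloxy)benzoyl chloride | CC(C)(C)C(=O)Oc1ccc(C(Cl)=O)c(OC(=O)C(C)(C)C)c1 | intermediate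
12 | 4-{[6-(methoxyacetyl)-2,3,4-trimethoxyphenoxy]carbonyl}-1,3-phenylene bis(2,2-dimethylpropanoate) | COCC(=O)c1cc(OC)c(OC)c(OC)c1OC(=O)c1ccc(OC(=O)C(C)(C)C)cc1OC(=O)C(C)(C)C | intermediate
13 | 4-[3-(2-hydroxy-3,4,5-trimethoxyphenyl)-2-methoxy-3-oxopropanoyl]-1,3-phenylene bis(2,2-dimethylpropanoate), racemic, keto form (not isolated) | COC(C(=O)c1cc(OC)c(OC)c(OC)c1O)C(=O)c1ccc(OC(=O)C(C)(C)C)cc1OC(=O)C(C)(C)C | intermediate
14 | 4-(3,6,7,8-tetramethoxy-4-oxo-4H-chromen-2-yl)-1,3-phenylene bis(2,2-dimethylpropanoate) | COc1cc2c(=O)c(OC)c(-c3ccc(OC(=O)C(C)(C)C)cc3OC(=O)C(C)(C)C)oc2c(OC)c1OC | intermediate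
15 | 4-[3,6,7,8-tetramethoxy-4-oxo-5-(trifluoroacetoxy)-4H-chromen-2-yl]-1,3-phenylene bis(2,2-dimethylpropanoate) (not isolated) | COc1c(OC)c(OC(=O)C(F)(F)F)c2c(=O)c(OC)c(-c3ccc(OC(=O)C(C)(C)C)cc3OC(=O)C(C)(C)C)oc2c1OC | intermediate
16 | 4-(5-hydroxy-3,6,7,8-tetramethoxy-4-oxo-4H-chromen-2-yl)-1,3-phenylene bis(2,2-dimethylpropanoate) | COc1c(OC)c(O)c2c(=O)c(OC)c(-c3ccc(OC(=O)C(C)(C)C)cc3OC(=O)C(C)(C)C)oc2c1OC | intermediate
17 | 5,2',4'-trihydroxy-3,6,7,8-tetramethoxyflavone | COc1c(OC)c(O)c2c(=O)c(OC)c(-c3ccc(O)cc3O)oc2c1OC | target

## Step count and risks

Total step count: 9. Longest linear sequence: 7 steps (steps 1, 2, 3, 6, 7, 8 and 9); steps 4 and 5 form the short branch to 11.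

Step 8 (key step). Three things can go wrong:
- Over-oxidation of ring A by the hypervalent iodine reagent, starting by electron transfer from the trimethoxy ring or by oxidative demethylation once any free C5 phenol is present next to the C8 methoxy group.
- Slow metalation, because C5–H is flanked by the C6 methoxy group.
- Acyl exchange or partial loss of the pivalates in hot acid. This is harmless as long as ring B stays acylated, since step 9 removes all esters.

The fallback sets out from 14 and returns at 16 without C–H metalation. Electrophilic bromination with N-bromosuccinimide in MeCN should go to the only open position of the electron-rich ring A and give 4-(5-bromo-3,6,7,8-tetramethoxy-4-oxo-4H-chromen-2-yl)-1,3-phenylene bis(2,2-dimethylpropanoate) F1. Miyaura borylation (B2pin2, Pd(OAc)2, SPhos, KOAc, dioxane, 90 °C) should convert it into 4-[3,6,7,8-tetramethoxy-4-oxo-5-(4,4,5,5-tetramethyl-1,3,2-dioxaborolan-2-yl)-4H-chromen-2-yl]-1,3-phenylene bis(2,2-dimethylpropanoate) F2. Oxidation of the C–B bond with NaBO3·4H2O in THF/H2O at room temperature then gives 16.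

Step 3 (Fries rearrangement). The methoxyacetyl cation can lose carbon monoxide, which would lead to methoxymethylation of the ring instead of acylation. Intermolecular acyl transfer could also reach the position meta to the oxygen. The fallback sets out from 3 and returns at 7 by directed ortho-metalation. Protection with chloromethyl methyl ether and iPr2NEt gives 1,2,3-trimethoxy-4-(methoxymethoxy)benzene F3. Lithiation with n-BuLi and TMEDA in THF at 0 °C goes ortho to the acetal oxygen, and addition of N,2-dimethoxy-N-methylacetamide gives 2-methoxy-1-[3,4,5-trimethoxy-2-(methoxymethoxy)phenyl]ethan-1-one F4. HCl in MeOH removes the acetal and gives 7.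

Step 7 (rearrangement and cyclisation). The amide base may attack the pivalates or cause them to migrate. If the C2' ester is lost, ring closure through the ring B phenol would give the isomeric chromone. The fallback sets out from 7, carries ring B as benzyl ethers through the base step, and returns at 14:
- 2,4-Bis(benzyloxy)benzoyl chloride F5, made from the corresponding commercial acid with oxalyl chloride, acylates 7 (Et3N, DMAP) to 6-(methoxyacetyl)-2,3,4-trimethoxyphenyl 2,4-bis(benzyloxy)benzoate F6.
- Rearrangement with LiN(SiMe3)2 gives 1-[2,4-bis(benzyloxy)phenyl]-3-(2-hydroxy-3,4,5-trimethoxyphenyl)-2-methoxypropane-1,3-dione F7.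
- TsOH in toluene closes it to 2-[2,4-bis(benzyloxy)phenyl]-3,6,7,8-tetramethoxy-4H-chromen-4-one F8.
- Hydrogenolysis (H2, Pd/C, EtOAc) gives 2-(2,4-dihydroxyphenyl)-3,6,7,8-tetramethoxy-4H-chromen-4-one F9.
- Pivaloyl chloride with Et3N and DMAP acylates its only two hydroxyls and gives 14.

Step 4 (pivaloylation of the hydroxy acid). The mixed anhydride may be attacked at the aroyl carbonyl by the phenol of a second molecule, which leads to oligoesters. Acylation of the hydrogen-bonded C2 hydroxyl may also stay incomplete. The fallback sets out from 8, masks the carboxyl group first, and returns at 10. Alkylation of the carboxylate with benzyl bromide and KHCO3 in DMF gives benzyl 2,4-dihydroxybenzoate F10. Pivaloyl chloride with Et3N and DMAP gives benzyl 2,4-bis(2,2-dimethylpropanoyloxy)benzoate F11. Hydrogenolysis (H2, Pd/C, EtOAc) frees the acid 10.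

## Further compounds

F1 | step 8 | 4-(5-bromo-3,6,7,8-tetramethoxy-4-oxo-4H-chromen-2-yl)-1,3-phenylene bis(2,2-dimethylpropanoate) | COc1c(OC)c(Br)c2c(=O)c(OC)c(-c3ccc(OC(=O)C(C)(C)C)cc3OC(=O)C(C)(C)C)oc2c1OC
F2 | step 8 | 4-[3,6,7,8-tetramethoxy-4-oxo-5-(4,4,5,5-tetramethyl-1,3,2-dioxaborolan-2-yl)-4H-chromen-2-yl]-1,3-phenylene bis(2,2-dimethylpropanoate) | COc1c(OC)c(B3OC(C)(C)C(C)(C)O3)c2c(=O)c(OC)c(-c4ccc(OC(=O)C(C)(C)C)cc4OC(=O)C(C)(C)C)oc2c1OC
F3 | step 3 | 1,2,3-trimethoxy-4-(methoxymethoxy)benzene | COCOc1ccc(OC)c(OC)c1OC
F4 | step 3 | 2-methoxy-1-[3,4,5-trimethoxy-2-(methoxymethoxy)phenyl]ethan-1-one | COCOc1c(C(=O)COC)cc(OC)c(OC)c1OC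
F5 | step 7 | 2,4-bis(benzyloxy)benzoyl chloride | O=C(Cl)c1ccc(OCc2ccccc2)cc1OCc1ccccc1
F6 | step 7 | 6-(methoxyacetyl)-2,3,4-trimethoxyphenyl 2,4-bis(benzyloxy)benzoate | COCC(=O)c1cc(OC)c(OC)c(OC)c1OC(=O)c1ccc(OCc2ccccc2)cc1OCc1ccccc1
F7 | step 7 | 1-[2,4-bis(benzyloxy)phenyl]-3-(2-hydroxy-3,4,5-trimethoxyphenyl)-2-methoxypropane-1,3-dione (racemic) | COC(C(=O)c1cc(OC)c(OC)c(OC)c1O)C(=O)c1ccc(OCc2ccccc2)cc1OCc1ccccc1
F8 | step 7 | 2-[2,4-bis(benzyloxy)phenyl]-3,6,7,8-tetramethoxy-4H-chromen-4-one | COc1cc2c(=O)c(OC)c(-c3ccc(OCc4ccccc4)cc3OCc3ccccc3)oc2c(OC)c1OC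
F9 | step 7 | 2-(2,4-dihydroxyphenyl)-3,6,7,8-tetramethoxy-4H-chromen-4-one | COc1cc2c(=O)c(OC)c(-c3ccc(O)cc3O)oc2c(OC)c1OC
F10 | step 4 | benzyl 2,4-dihydroxybenzoate | O=C(OCc1ccccc1)c1ccc(O)cc1O
F11 | step 4 | benzyl 2,4-bis(2,2-dimethylpropanoyloxy)benzoate | CC(C)(C)C(=O)Oc1ccc(C(=O)OCc2ccccc2)c(OC(=O)C(C)(C)C)c1
A1 | alternative 1 | 2-[2,4-bis(benzyloxy)phenyl]-5-hydroxy-6,7,8-trimethoxy-4H-chromen-4-one | COc1c(OC)c(O)c2c(=O)cc(-c3ccc(OCc4ccccc4)cc3OCc3ccccc3)oc2c1OC
A2 | alternative 1 | 2-iodo-4,5,6-trimethoxybenzene-1,3-diol | COc1c(O)c(I)c(O)c(OC)c1OC
A3 | alternative 1 | 2,4-bis(benzyloxy)-1-ethynylbenzene | C#Cc1ccc(OCc2ccccc2)cc1OCc1ccccc1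
A4 | alternative 2 | 2-[2,4-bis(benzyloxy)phenyl]-3,5,6,7,8-pentamethoxy-4H-chromen-4-one | COc1c(-c2ccc(OCc3ccccc3)cc2OCc2ccccc2)oc2c(OC)c(OC)c(OC)c(OC)c2c1=O
A5 | alternative 2 | 2,3,4,5-tetramethoxy-6-(trimethylsilyl)phenyl trifluoromethanesulfonate | COc1c(OC)c(OC)c([Si](C)(C)C)c(OS(=O)(=O)C(F)(F)F)c1OC
A6 | alternative 2 | methyl 3-[2,4-bis(benzyloxy)phenyl]-2-methoxy-3-oxopropanoate (racemic) | COC(=O)C(OC)C(=O)c1ccc(OCc2ccccc2)cc1OCc1ccccc1
A7 | alternative 2 | 3,4,5,6-tetramethoxybenzyne | COC1=C(OC)C(OC)=C(OC)C#C1
A8 | alternative 3 | 2-[2,4-bis(benzyloxy)phenyl]-5-hydroxy-3,6,7,8-tetramethoxy-4H-chromen-4-one | COc1c(OC)c(O)c2c(=O)c(OC)c(-c3ccc(OCc4ccccc4)cc3OCc3ccccc3)oc2c1OC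
A9 | alternative 3 | 4-{6-[2,4-bis(benzyloxy)phenyl]-5-methoxy-4-oxo-4H-pyran-2-yl}-2,3,4-trimethoxycyclobut-2-en-1-one (racemic) | COC1=C(OC)C(OC)(c2cc(=O)c(OC)c(-c3ccc(OCc4ccccc4)cc3OCc3ccccc3)o2)C1=O
A10 | alternative 3 | (3Z)-4-{6-[2,4-bis(benzyloxy)phenyl]-5-methoxy-4-oxo-4H-pyran-2-yl}-2,3,4-trimethoxybuta-1,3-dien-1-one | O=C=C(OC)/C(OC)=C(/OC)c1cc(=O)c(OC)c(-c2ccc(OCc3ccccc3)cc2OCc2ccccc2)o1
A11 | alternative 3 | 3,4-dimethoxycyclobut-3-ene-1,2-dione | COC1=C(OC)C(=O)C1=O
A12 | alternative 3 | 2-[2,4-bis(benzyloxy)phenyl]-3-methoxy-4H-pyran-4-one | COc1c(-c2ccc(OCc3ccccc3)cc2OCc2ccccc2)occc1=O
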